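Conventions used throughout: eremophilane numbering for all decalins (ring A = C1–C5 and C10, ring B = C5–C10, C14 on C5, C15 on C4); β is the face of the decalin that carries C14; "11,12,13-trinoreremophilane" is the 4,5-dimethyldecalin core without the three-carbon unit on C7.

## The problem

The target is a trans-fused eremophilane with seven stereocentres: 2α-OH (axial), 4β-CH3, 5β-CH3 (quaternary), 7β-isopropenyl, 8α-OH, 9α-O-acyl and 10α-H. The quaternary C5 lies between the stereocentres C4 and C10, and every other centre has to be related to it. Once the fusion is trans, the axial C14 screens the β face of both rings. That helps where a reagent must arrive from α: hydrogen at C4, a proton at C10, an epoxide oxygen across C7=C8. It works against the two β groups that are syn-axial to C14, the isopropenyl group on C7 and the hydrogen on C9, so these two centres need a stereospecific or an equilibrating step, not approach control. The (E)-3-methylpent-2-enoate (conjugate addition, deconjugation through its dienolate, migration to the cis hydroxyl on C8) and the isopropenyl group (acid, hydrogenation, electrophiles) will not survive rough treatment and must enter late, and three secondary oxygens have to be told apart. The enabling feature is that C8 and C9 carry vicinal oxygens, C9 is bonded to the ring-fusion carbon C10, and C2 carries an oxygen. Ring A with a C8–C9 bridge between C3 and C10 is therefore the Diels–Alder adduct of an o-quinone monoketal (C3, C4, C5, C10, C9, C8) with a vinyl ether (C1, C2), and a [3,3] shift of the C8 vinyl carbinol makes C5–C6 and ring B. The price is that this shift can only give a cis fusion and the endo adduct a 2β oxygen, so C10 and C2 must be corrected, and the racemic adduct must be resolved.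

## Retrosynthesis

**Ester and silyl ether.** Target 31 is traced to silyl ether 30 and then, by cutting the O9–acyl bond, to diol 26 and acid 27. Acylating earlier would expose the enoate to the organocopper step and place an alkoxide cis to it. The forward reaction must distinguish equatorial O9 from axial O8, which the stannylene acetal 28 (with acid chloride 29) is chosen to do. O2 stays masked as a silyl ether that fluoride removes without base.

**C7–isopropenyl bond.** Diol 26 is cut between C7 and the isopropenyl carbon to epoxy alcohol 24 and isopropenylmagnesium bromide 25. A conjugate addition to a 7-en-9-one or an enolate alkylation would bring the group in from the open α face. Trans-diaxial opening of a 7α,8α-epoxide is stereospecific, places the group 7β and creates the 8α hydroxyl in the same step. The precursor is three carbons smaller and stores two stereocentres in one epoxide. The forward step must attack C7, not C8, and tolerate the syn-axial C14.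

**Epoxide, alkene and the C9 oxygen.** Epoxide 24 comes from allylic alcohol 23 (hydroxyl direction and steric bias both point to the α face). Alcohol 23 comes from methoxymethyl ether 22, and the C7=C8 double bond of 22 from ketone 20 through enol triflate 21. The neighbouring cut, reduction of a 7-en-9-one, is rejected: hydride would enter C9 from the α face and give the 9β alcohol. C9 is therefore never made by hydride addition; it is carried as the α-alkoxy ketone, in which the 9α (equatorial) configuration is the stable one.

**Ring A.** Silyl ether 20 goes back through alcohol 19 and 4-nitrobenzoate 18 to the 2β alcohol 17 (Mitsunobu inversion, equatorial to axial), and 17 to the 3-ene 16 by hydrogenation. The hydrogenation is placed after the ring fusion is trans, because only then does the axial C14 next to C4 give a reliable α-face bias. An oxidation and bulky-hydride reduction at C2 was considered but would not spare the C8 ketone.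

**C10.** Ketone 16 is traced to the diosphenol ether 14 by removing the hydrogens at C10 and C9 (through dilithium species 15). Epimerising C10 next to a C9 ketone was considered and set aside: cis and trans 5-methyl-9-decalones lie close in energy, and kinetic protonation of ring-fusion enolates beside an angular methyl tends to the cis series. Hydrogenation of C9=C10 would add both hydrogens to one face. Dissolving-metal reduction protonates C10 axially and anti to C14 and is the classical route to trans-decalones. Ether 14 comes from diosphenol 13, which is what the ketone and ketal of 12 become on hydrolysis. The second quinone oxygen thus serves twice, as the C9 oxygen and as the handle that erases and resets C10. The benzyl ether is cleaved in the same reduction.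

**Key disconnection.** The cis-decalone 12 is cut at C5–C6 with re-formation of C3–C8, giving the bridged vinyl carbinol 9 (through alkoxide 10 and enolate 11). One ring, one skeletal bond and the quaternary centre are traded for a bicyclo[2.2.2]octene. The forward shift needs the vinyl group syn to the ring alkene. The structures of 9 and 12 were checked: vinyl and benzyloxy are both syn to the alkene bridge, which leads to 2β-OBn, a cis fusion and the C5 configuration of the target.

**Vinyl carbinol.** Carbinol 9 is cut at C7–C8 to ketone 7 and vinylmagnesium bromide 8. Ketone 7 is one enantiomer of the racemic adduct 6; resolution is placed at the first chiral compound so that nothing made later is discarded.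

**Bicyclooctenone.** Adduct 6 is cut at C2–C3 and C1–C10 to benzyl vinyl ether 4 and the o-quinone monoketal 5, made in the flask from phenol 3. Both ring oxygens, the C2 oxygen, both methyl groups and all ring-A carbons are then in place.

**Arene.** Phenol 3 comes from bromophenol 2 by methoxylation and 2 from 3,4-dimethylphenol 1.

## Roads not taken

**Alternative 1:** Cut C8–C9. SmI2 (divalent samarium) would couple the two aldehydes of the ring-A dialdehyde A1 to the 2-O-silyl 8α,9α-diol A2. A2 is identical with diol 26, so this road would join the chosen one two steps from the end. It makes both carbinol centres and ring B in one step and needs no epoxide, no organocopper step and no correction of C9 or C10. In the endgame it is better than the chosen plan. Its weak point is A1: a cyclohexane that already carries C2, C4, the quaternary C5 and C10, plus an isopropenyl-bearing C7 that is α to an aldehyde and epimerisable, as is C10. The key step does nothing to build these. The cyclisation must also place the isopropenyl group axial and syn to C14 and choose the α,α diol over the β,β diol, and nothing in A1 enforces either. The chosen plan sets against this that the quaternary centre and ring B are made together, stereospecifically, from a compound three steps away from a commercial phenol.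

**Alternative 2:** Cut C1–C10 and C5–C6. Mn(OAc)3 (trivalent manganese) would oxidise the acyclic β-keto ester A3 to the C1 radical, which closes 6-endo onto C10, and the C5 radical then adds to the vinyl ketone terminus to give the trans-decalin-2,8-dione A4. This makes both rings, the quaternary centre and the trans fusion in one step, and A4 already has the 9α oxygen beside a C8 ketone; the chosen plan spends three steps (7 to 9) to reach the same ring-B pattern. Against it, A3 needs two remote stereocentres (C4 and C9) set independently across an E-trisubstituted alkene. The second closure is a tertiary radical adding to a polymerisable α'-silyloxy vinyl ketone. The ester carbon must be removed afterwards, and the C2 and C8 ketones of A4 must be differentiated, the same problem that made a 2,8-dione unattractive in the chosen route. The chosen plan is longer but has a stereospecific pericyclic step at the quaternary centre and one early resolution in place of two asymmetric operations.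

**Alternative 3:** Cut C1–C2. Cathodic reduction of the α-methylene ketone A5 would join C1 to the aldehyde carbon C2, close ring A and, after protonation of the C9 enolate at C10, give the 2-hydroxy-trans-decal-9-one A6. It is short, forms the C2 carbinol without a protecting group and uses no stoichiometric metal. For the target it leaves most of the work undone: A6 has no oxygen at C8 and no C7 substituent. The axial 2α hydroxyl and the trans fusion would both depend on kinetic protonation or coupling with no clear bias, and the 9-ketone would later need hydride from the screened β face. A5 is a dimerisation-prone enone and already needs the vicinal C4/C5 pair built acyclically. In step count to a decalin it may equal or beat the chosen plan, which sets against that a complete, correctly placed oxygen pattern (C2, C8, C9) from the cycloaddition.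

Key step: step 6

Remark on the chemistry: (E)-3-methylpent-2-enoic acid (27) is taken as a purchasable, geometrically pure acid.

## Route

Step 1
Reactants: 1 3,4-dimethylphenol
Product: 2 2-bromo-4,5-dimethylphenol
Conditions: Br2 (1.0 equiv), CH2Cl2, 0 °C
Reagents that add atoms: bromine, BrBr
Why: Electrophilic aromatic bromination; the para position is blocked and, of the two ortho positions, only C6 is not wedged between OH and a methyl group, so 2 should be the main monobromide.

Step 2
Reactants: 2 2-bromo-4,5-dimethylphenol
Product: 3 2-methoxy-4,5-dimethylphenol
Conditions: NaOMe (excess), CuBr (10 mol %), DMF/MeOH, 110 °C; aq. HCl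
Reagents that add atoms: sodium methoxide, [Na+].[O-]C
Why: Ullmann-type methoxylation catalysed by CuBr (monovalent copper), the reaction that converts 2-bromo-4-methylphenol into 2-methoxy-4-methylphenol; the phenoxide is tolerated.

Step 3
Reactants: 3 2-methoxy-4,5-dimethylphenol; 4 benzyl vinyl ether
Product: 6 racemic 7-benzyloxy-3,3-dimethoxy-5,6-dimethylbicyclo[2.2.2]oct-5-en-2-one (benzyloxy on the carbon next to the carbonyl-side bridgehead and syn to the C5=C6 bridge), via masked o-benzoquinone 5 (not isolated)
Conditions: PhI(OAc)2 added slowly, MeOH, 4 (10 equiv), rt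
Reagents that add atoms: methanol, CO
Why: Oxidative dearomatisation by PhI(OAc)2 (trivalent iodine) in methanol gives the o-quinone monoketal 5, an electron-poor diene that the excess enol ether should trap in an inverse-demand Diels–Alder reaction before it dimerises (the ring methyls slow dimerisation). The nucleophilic CH2 of the enol ether bonds to the δ-carbon of the dienone, so the benzyloxy carbon ends next to the carbonyl-side bridgehead, and the endo rule places OBn syn to the new alkene; the three stereocentres are set relative to each other.

Step 4
Reactants: 6 racemic bicyclooctenone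
Product: 7 7-benzyloxy-3,3-dimethoxy-5,6-dimethylbicyclo[2.2.2]oct-5-en-2-one as the single enantiomer of the SMILES in the list
Conditions: preparative SFC, amylose tris(3,5-dimethylphenylcarbamate) phase, CO2/i-PrOH
Reagents that add atoms: none
Why: Resolution by chromatography on a chiral phase, for which the rigid ketone with its benzyl group is a suitable substrate; it is done at the first chiral compound, and the absolute configuration of the retained enantiomer is to be secured crystallographically on a heavy-atom derivative.

Step 5
Reactants: 7 resolved bicyclooctenone; 8 vinylmagnesium bromide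
Product: 9 7-benzyloxy-3,3-dimethoxy-5,6-dimethyl-2-vinylbicyclo[2.2.2]oct-5-en-2-ol (vinyl syn to the C5=C6 bridge)
Conditions: THF, −78 → 0 °C; aq. NH4Cl
Reagents that add atoms: none
Why: Grignard 1,2-addition to a ketone that cannot enolise (its α-carbons are a ketal carbon and a bridgehead); approach past the flat alkene bridge, away from the C–H bonds of the saturated bridge, should place vinyl syn to the alkene and set the carbinol centre as the [3,3] shift needs.

Step 6
Reactants: 9 2-vinylbicyclo[2.2.2]oct-5-en-2-ol
Product: 12 2β-benzyloxy-9,9-dimethoxy-10βH-11,12,13-trinoreremophil-3-en-8-one (cis-fused), via potassium alkoxide 10 (not isolated), via potassium enolate 11 (not isolated)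
Conditions: KH, 18-crown-6, THF, 0 °C → rt; aq. NH4Cl
Reagents that add atoms: none
Why: KH deprotonates the tertiary alcohol and the crown ether frees the alkoxide 10, whose 1,5-diene (vinyl C6=C7, carbinol C8, bridgehead C3, ring alkene C4=C5) undergoes an anionic oxy-Cope [3,3] shift through the boat-like array that the bicycle enforces. The bridgehead–carbinol bond C3–C8 breaks, C6 bonds to C5, and the C8 enolate 11 results and is protonated at C7 on work-up. The closest known reaction is the anionic oxy-Cope rearrangement of 2-vinylbicyclo[2.2.2]oct-5-en-2-ols from masked o-benzoquinone adducts to cis-decalins. Ring B (six-membered) closes by sigmatropic bond formation while the bridged bicycle opens to the fused one; ring A is inherited. The new quaternary centre C5 is controlled by the bicycle: C6 can reach only the face of C5 turned toward the C8–C9 bridge, so C14 and H10 end cis and the absolute configuration follows from 7. The step needs the vinyl group syn to the alkene, secured in step 5, and it needs rearrangement to outrun cleavage of the alkoxide, which the alkoxide acceleration at room temperature should secure. The endo benzyloxy group ends 2β; C2 and C10 are corrected later.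

Step 7
Reactants: 12 cis-fused keto ketal
Product: 13 2β-benzyloxy-9-hydroxy-11,12,13-trinoreremophila-3,9(10)-dien-8-one (diosphenol)
Conditions: CF3CO2H/H2O (9:1), CH2Cl2, 0 °C → rt
Reagents that add atoms: water, O
Why: Acid hydrolysis of the α-keto dimethyl ketal gives the 8,9-dione, which should enolise toward the ring-fusion carbon to the more substituted diosphenol, as 3,4-diketo steroids exist as 4-hydroxy-4-en-3-ones; the cis C10 centre is erased on purpose.

Step 8
Reactants: 13 diosphenol
Product: 14 2β-benzyloxy-9-(methoxymethoxy)-11,12,13-trinoreremophila-3,9(10)-dien-8-one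
Conditions: MOMCl, i-Pr2NEt, CH2Cl2, 0 °C → rt
Reagents that add atoms: chloromethyl methyl ether, COCCl
Why: O-alkylation of the acidic enol; the acetal ether is inert to dissolving metal and, unlike a silyl group, cannot migrate between O9 and the O8 enolate.

Step 9
Reactants: 14 diosphenol methoxymethyl ether
Product: 16 2β-hydroxy-9α-(methoxymethoxy)-10αH-11,12,13-trinoreremophil-3-en-8-one (trans-fused), via dilithium enolate alkoxide 15 (not isolated)
Conditions: Li (6 equiv), NH3/THF, t-BuOH (1 equiv), −78 °C; isoprene, then NH4Cl; K2CO3, MeOH, rt
Reagents that add atoms: none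
Why: Dissolving-metal (Birch-type) reduction of the enone protonates the β-carbon C10 with the new C–H bond axial to ring B and anti to the axial C14 on the neighbouring quaternary carbon, the rule by which 10-methyl-1(9)-octal-2-ones give trans-decalones, so the 10α-H fusion is set. The enolate shields C8 and the C9 alkoxy group until the quench, and the benzyl ether is cleaved to toluene in the same pot. Protonation at C9 and brief base equilibration should leave the alkoxy group equatorial (9α), because the axial epimer would be syn-axial to C14.

Step 10
Reactants: 16 trans-fused 3-ene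
Product: 17 2β-hydroxy-9α-(methoxymethoxy)-10αH-11,12,13-trinoreremophilan-8-one (4β-methyl)
Conditions: H2 (1 atm), Rh/Al2O3, EtOH, rt
Reagents that add atoms: none
Why: Heterogeneous hydrogenation of a trisubstituted alkene; in the trans-decalin the axial C14 on the neighbouring C5 blocks the β face, so hydrogen should enter from α and C15 end β (equatorial, cis to C14). Rh/Al2O3 is chosen because it seldom hydrogenolyses or isomerises allylic alcohols.

Step 11
Reactants: 17 2β-alcohol
Product: 18 9α-(methoxymethoxy)-2α-(4-nitrobenzoyloxy)-10αH-11,12,13-trinoreremophilan-8-one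
Conditions: 4-O2NC6H4CO2H, PPh3, DIAD, THF, 0 °C → rt
Reagents that add atoms: 4-nitrobenzoic acid, OC(=O)c1ccc(cc1)[N+](=O)[O-]
Why: Mitsunobu inversion of an unhindered equatorial secondary alcohol (SN2 at C2 by the carboxylate), modelled on the 3β to 3α inversion of 5α-steroids; it turns the endo-derived 2β oxygen into the axial 2α oxygen of the target.

Step 12
Reactants: 18 2α-(4-nitrobenzoate)
Product: 19 2α-hydroxy-9α-(methoxymethoxy)-10αH-11,12,13-trinoreremophilan-8-one
Conditions: K2CO3, MeOH, rt
Reagents that add atoms: none
Why: Base-catalysed methanolysis of an activated aryl ester; C9, the only stereocentre α to the ketone, is already in its stable equatorial configuration.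

Step 13
Reactants: 19 2α-alcohol
Product: 20 2α-(tert-butyldimethylsilyloxy)-9α-(methoxymethoxy)-10αH-11,12,13-trinoreremophilan-8-one
Conditions: TBSCl, imidazole, DMF, 40 °C
Reagents that add atoms: tert-butyldimethylsilyl chloride, CC(C)(C)[Si](C)(C)Cl
Why: Silylation of a secondary alcohol; the silyl ether should survive amide base, the palladium step, Me2BBr at −78 °C and the organocopper step, and is removable at the end by fluoride without base.

Step 14
Reactants: 20 silyl ether ketone
Product: 21 2α-(tert-butyldimethylsilyloxy)-9α-(methoxymethoxy)-10αH-11,12,13-trinoreremophil-7-en-8-yl trifluoromethanesulfonate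
Conditions: KN(SiMe3)2, THF, −78 °C; then N-(5-chloro-2-pyridyl)triflimide, −78 °C
Reagents that add atoms: N-(5-chloropyridin-2-yl)-N-(trifluoromethylsulfonyl)trifluoromethanesulfonamide, FC(F)(F)S(=O)(=O)N(c1ccc(Cl)cn1)S(=O)(=O)C(F)(F)F
Why: Kinetic enolisation of the α-alkoxy ketone by a bulky amide should occur at the C7 methylene, away from C9, whose only α-hydrogen is axial and syn to C14; trapping at low temperature gives the 7-enol triflate.

Step 15
Reactants: 21 enol triflate
Product: 22 2α-(tert-butyldimethylsilyloxy)-9α-(methoxymethoxy)-10αH-11,12,13-trinoreremophil-7-ene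
Conditions: Pd(OAc)2 (5 mol %), PPh3, Bu3N, HCO2H, DMF, 60 °C
Reagents that add atoms: none
Why: Palladium-catalysed reduction of an enol triflate by formate (oxidative addition to zerovalent palladium, formate exchange, decarboxylation, reductive elimination) fixes the double bond at C7=C8.

Step 16
Reactants: 22 allylic methoxymethyl ether
Product: 23 2α-(tert-butyldimethylsilyloxy)-10αH-11,12,13-trinoreremophil-7-en-9α-ol
Conditions: Me2BBr, CH2Cl2, −78 °C; then aq. NaHCO3/THF
Reagents that add atoms: none
Why: Me2BBr cleaves methoxymethyl ethers at −78 °C through the bromomethyl ether, which hydrolyses on bicarbonate work-up; the silyl ether and the alkene should be left untouched.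

Step 17
Reactants: 23 allylic alcohol
Product: 24 7α,8α-epoxy-2α-(tert-butyldimethylsilyloxy)-10αH-11,12,13-trinoreremophilan-9α-ol
Conditions: VO(acac)2 (5 mol %), t-BuOOH, CH2Cl2, 0 °C → rt
Reagents that add atoms: tert-butyl hydroperoxide, CC(C)(C)OO
Why: Hydroxyl-directed epoxidation of an allylic alcohol delivers oxygen syn to the 9α hydroxyl; the α face is also the one not screened by the axial C14, so both effects should give the 7α,8α-epoxide and set C7 and C8.

Step 18
Reactants: 24 epoxy alcohol; 25 isopropenylmagnesium bromide
Product: 26 2α-(tert-butyldimethylsilyloxy)-10αH-eremophil-11-ene-8α,9α-diol (7β-isopropenyl)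
Conditions: CuI (20 mol %), 25 (5 equiv), THF, −30 → 0 °C; aq. NH4Cl/NH3
Reagents that add atoms: none
Why: Copper-catalysed Grignard opening of a cyclohexene oxide; in the rigid trans-decalin only attack at C7 from the β face is trans-diaxial (Fürst–Plattner rule) and C8 is further deactivated by the C9 oxygen. The isopropenyl group should therefore enter 7β (axial) and the hydroxyl appear 8α, as nucleophiles open 2α,3α-epoxy-5α-steroids at C2 from the β face despite the syn-axial angular methyl.

Step 19
Reactants: 26 8α,9α-diol; 27 (E)-3-methylpent-2-enoic acid
Product: 30 2α-(tert-butyldimethylsilyloxy)-8α-hydroxy-10αH-eremophil-11-en-9α-yl (E)-3-methylpent-2-enoate, via stannylene acetal 28 (not isolated), via acid chloride 29 (not isolated)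
Conditions: 26, Bu2SnO, toluene, reflux, Dean–Stark; 27, (COCl)2, cat. DMF, CH2Cl2, 0 °C → rt, evaporated; 29 added to 28, toluene, 0 °C → rt
Reagents that add atoms: none
Why: Regioselective acylation of a cis-1,2-diol through its dibutylstannylene acetal, in which the equatorial oxygen (O9) is the one acylated; the acid chloride is used without amine base, so no vinylketene forms and the E geometry and the conjugated position of the double bond should be kept.

Step 20
Reactants: 30 silyl ether ester
Product: 31 CNP0129603.2, 2α,8α-dihydroxy-10αH-eremophil-11-en-9α-yl (E)-3-methylpent-2-enoate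
Conditions: HF·pyridine, pyridine, THF, 0 °C → rt
Reagents that add atoms: none
Why: Fluoride cleavage of the secondary silyl ether under buffered, non-basic conditions that should neither move the ester from O9 to the cis O8 nor touch the isopropenyl group.

## Compound list

1 | 3,4-dimethylphenol | Cc1ccc(O)cc1C | starting material
2 | 2-bromo-4,5-dimethylphenol | Cc1cc(O)c(Br)cc1C | intermediate
3 | 2-methoxy-4,5-dimethylphenol | COc1cc(C)c(C)cc1O | intermediate
4 | benzyl vinyl ether | C=COCc1ccccc1 | starting material
5 | 6,6-dimethoxy-3,4-dimethylcyclohexa-2,4-dien-1-one (masked o-benzoquinone, not isolated) | COC1(OC)C=C(C)C(C)=CC1=O | intermediate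
6 | racemic 7-benzyloxy-3,3-dimethoxy-5,6-dimethylbicyclo[2.2.2]oct-5-en-2-one, benzyloxy syn to the C5=C6 bridge (racemate; the SMILES shows the enantiomer carried on) | O=C1C(OC)(OC)[C@H]2C[C@H](OCc3ccccc3)[C@@H]1C(C)=C2C | intermediate
7 | 7-benzyloxy-3,3-dimethoxy-5,6-dimethylbicyclo[2.2.2]oct-5-en-2-one, single enantiomer | O=C1C(OC)(OC)[C@H]2C[C@H](OCc3ccccc3)[C@@H]1C(C)=C2C | intermediate
8 | vinylmagnesium bromide | C=C[Mg]Br | starting material
9 | 7-benzyloxy-3,3-dimethoxy-5,6-dimethyl-2-vinylbicyclo[2.2.2]oct-5-en-2-ol, vinyl and benzyloxy syn to the C5=C6 bridge | C=C[C@]1(O)C(OC)(OC)[C@H]2C[C@H](OCc3ccccc3)[C@@H]1C(C)=C2C | intermediate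
10 | potassium alkoxide of 9 (not isolated) | C=C[C@]1([O-])C(OC)(OC)[C@H]2C[C@H](OCc3ccccc3)[C@@H]1C(C)=C2C.[K+] | intermediate
11 | potassium 7-en-8-olate of 12 (not isolated) | [K+].[O-]C1=CC[C@]2(C)C(C)=C[C@@H](OCc3ccccc3)C[C@@H]2C1(OC)OC | intermediate
12 | 2β-benzyloxy-9,9-dimethoxy-10βH-11,12,13-trinoreremophil-3-en-8-one (cis-fused) | C1C[C@]2(C)C(C)=C[C@@H](OCc3ccccc3)C[C@@H]2C(OC)(OC)C1=O | intermediate
13 | 2β-benzyloxy-9-hydroxy-11,12,13-trinoreremophila-3,9(10)-dien-8-one | C1C[C@]2(C)C(C)=C[C@@H](OCc3ccccc3)CC2=C(O)C1=O | intermediate
14 | 2β-benzyloxy-9-(methoxymethoxy)-11,12,13-trinoreremophila-3,9(10)-dien-8-one | C1C[C@]2(C)C(C)=C[C@@H](OCc3ccccc3)CC2=C(OCOC)C1=O | intermediate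
15 | dilithium 8-enolate 2-alkoxide of 16 (not isolated) | [Li+].[Li+].[O-]C1=C(OCOC)[C@@H]2C[C@H]([O-])C=C(C)[C@@]2(C)CC1 | intermediate
16 | 2β-hydroxy-9α-(methoxymethoxy)-10αH-11,12,13-trinoreremophil-3-en-8-one (trans-fused) | C1C[C@]2(C)C(C)=C[C@@H](O)C[C@H]2[C@H](OCOC)C1=O | intermediate
17 | 2β-hydroxy-9α-(methoxymethoxy)-10αH-11,12,13-trinoreremophilan-8-one (4β-methyl) | C1C[C@]2(C)[C@@H](C)C[C@@H](O)C[C@H]2[C@H](OCOC)C1=O | intermediate
18 | 9α-(methoxymethoxy)-2α-(4-nitrobenzoyloxy)-10αH-11,12,13-trinoreremophilan-8-one | C1C[C@]2(C)[C@@H](C)C[C@H](OC(=O)c3ccc(cc3)[N+](=O)[O-])C[C@H]2[C@H](OCOC)C1=O | intermediate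
19 | 2α-hydroxy-9α-(methoxymethoxy)-10αH-11,12,13-trinoreremophilan-8-one | C1C[C@]2(C)[C@@H](C)C[C@H](O)C[C@H]2[C@H](OCOC)C1=O | intermediate
20 | 2α-(tert-butyldimethylsilyloxy)-9α-(methoxymethoxy)-10αH-11,12,13-trinoreremophilan-8-one | C1C[C@]2(C)[C@@H](C)C[C@H](O[Si](C)(C)C(C)(C)C)C[C@H]2[C@H](OCOC)C1=O | intermediate
21 | 2α-(tert-butyldimethylsilyloxy)-9α-(methoxymethoxy)-10αH-11,12,13-trinoreremophil-7-en-8-yl trifluoromethanesulfonate | FC(F)(F)S(=O)(=O)OC1=CC[C@]2(C)[C@@H](C)C[C@H](O[Si](C)(C)C(C)(C)C)C[C@H]2[C@@H]1OCOC | intermediate
22 | 2α-(tert-butyldimethylsilyloxy)-9α-(methoxymethoxy)-10αH-11,12,13-trinoreremophil-7-ene | C1=CC[C@]2(C)[C@@H](C)C[C@H](O[Si](C)(C)C(C)(C)C)C[C@H]2[C@@H]1OCOC | intermediate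
23 | 2α-(tert-butyldimethylsilyloxy)-10αH-11,12,13-trinoreremophil-7-en-9α-ol | C1=CC[C@]2(C)[C@@H](C)C[C@H](O[Si](C)(C)C(C)(C)C)C[C@H]2[C@@H]1O | intermediate
24 | 7α,8α-epoxy-2α-(tert-butyldimethylsilyloxy)-10αH-11,12,13-trinoreremophilan-9α-ol | O1[C@@H]2C[C@]3(C)[C@@H](C)C[C@H](O[Si](C)(C)C(C)(C)C)C[C@H]3[C@H](O)[C@H]12 | intermediate
25 | isopropenylmagnesium bromide | C=C(C)[Mg]Br | starting material
26 | 2α-(tert-butyldimethylsilyloxy)-10αH-eremophil-11-ene-8α,9α-diol (7β-isopropenyl) | C=C(C)[C@H]1C[C@]2(C)[C@@H](C)C[C@H](O[Si](C)(C)C(C)(C)C)C[C@H]2[C@H](O)[C@@H]1O | intermediate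
27 | (E)-3-methylpent-2-enoic acid | OC(=O)/C=C(\C)CC | starting material
28 | 8,9-O-dibutylstannylene acetal of 26 (not isolated) | C=C(C)[C@H]1C[C@]2(C)[C@@H](C)C[C@H](O[Si](C)(C)C(C)(C)C)C[C@H]2[C@@H]3O[Sn](CCCC)(CCCC)O[C@H]13 | intermediate
29 | (E)-3-methylpent-2-enoyl chloride (not isolated) | ClC(=O)/C=C(\C)CC | intermediate
30 | 2α-(tert-butyldimethylsilyloxy)-8α-hydroxy-10αH-eremophil-11-en-9α-yl (E)-3-methylpent-2-enoate | C=C(C)[C@H]1C[C@]2(C)[C@@H](C)C[C@H](O[Si](C)(C)C(C)(C)C)C[C@H]2[C@H](OC(=O)/C=C(\C)CC)[C@@H]1O | intermediate
31 | CNP0129603.2, 2α,8α-dihydroxy-10αH-eremophil-11-en-9α-yl (E)-3-methylpent-2-enoate | C=C(C)[C@H]1C[C@]2(C)[C@@H](C)C[C@H](O)C[C@H]2[C@H](OC(=O)/C=C(\C)CC)[C@@H]1O | target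

## Step count and least certain steps

Total step count: 20. Longest linear sequence: 20 steps (1 to 31); 4, 8, 25 and 27 are purchased.

**Step 6 (key step).** The accepting alkene carbon is fully substituted, so the shift may be slow, and the alkoxide may then fragment instead of rearranging. Fallback, from 9 to 12: silylate 9 (Me3SiCl, imidazole) to the trimethylsilyl ether F1 and heat it in a sealed, base-washed tube (toluene, about 220 °C). This neutral siloxy-Cope rearrangement uses the same [3,3] bond change without a free alkoxide and gives the trimethylsilyl enol ether F2. Methanolysis (K2CO3, MeOH) returns the route to 12.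

**Step 7.** The α-keto ketal is deactivated toward hydrolysis, and the acid it needs may ionise the allylic C2 benzyl ether or stop at the enol ether. Fallback, from 12 to 13: eliminate methanol under aprotic, buffered conditions (Me3SiOTf, i-Pr2NEt, CH2Cl2) to the 9-methoxy dienone F3. Then demethylate this diosphenol methyl ether by SN2 attack of NaSEt in DMF, the diosphenolate being the leaving group, which gives 13.

**Step 9.** Oxygen may be lost by over-reduction of the α-alkoxy ketone if the enolate is protonated while lithium remains, or by cleavage of the allylic C2–O bond in competition with the benzyl–O bond. Fallback, from 14 to 17: separate the two reductive events. Titrate lithium in ammonia into 14 only until the enone is consumed, which keeps the benzyl ether and gives the trans-fused benzyl ether F4. Hydrogen over Pd/C then saturates C3=C4 from the α face and removes the benzyl group by hydrogenolysis, rejoining the route at 17.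

**Step 14.** Enolisation may lose regiocontrol and go toward C9, whose alkoxy-substituted enolate is the more stable one; the result would be an enol ether after reduction. Fallback, from 20 to 22: condense 20 with 4-toluenesulfonylhydrazide to the tosylhydrazone F5 and carry out a Shapiro reaction (LiN(i-Pr)2 in excess, THF, −78 → 0 °C, water quench). The dianion forms at the C7 methylene, and loss of sulfinate and nitrogen gives 22 directly, bypassing 21.

**Step 18.** The opening may be slow or misdirected: axial approach to C7 is syn-axial to C14, and the magnesium halide may open the epoxide to a bromohydrin or trigger a hydride shift to a ketone. Fallback, from 24 to 26: open the epoxide with the slim, linear nucleophile LiC≡CSiMe3 and BF3·OEt2 (THF, −78 °C) to the 7β-(trimethylsilylethynyl) diol F6. Remove the C-silyl group (K2CO3, MeOH) to the 7β-ethynyl diol F7. Methylalumination of the terminal alkyne (Me3Al, Cp2ZrCl2, CH2Cl2) followed by protonolysis puts methyl on the inner carbon and gives the isopropenyl group of 26.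

**Step 19.** Regiocontrol may be incomplete (acylation at O8, diacylation, or migration of the acyl group to the cis O8), and the double bond of the acid chloride may isomerise. Fallback, from 26 and 27 to 30: couple the free acid directly with dicyclohexylcarbodiimide and catalytic 4-dimethylaminopyridine (CH2Cl2, 0 °C). This relies on the higher reactivity of the equatorial O9 over the axial O8 and needs neither tin nor acid chloride. It makes no compound outside the list (F0), and any O8 ester can be returned to 26 by methanolysis.

## Further compounds

F1 | step 6 | trimethylsilyl ether of 9 | C=C[C@]1(O[Si](C)(C)C)C(OC)(OC)[C@H]2C[C@H](OCc3ccccc3)[C@@H]1C(C)=C2C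
F2 | step 6 | trimethylsilyl enol ether of 12 (7-en-8-yl silyl ether) | C[Si](C)(C)OC1=CC[C@]2(C)C(C)=C[C@@H](OCc3ccccc3)C[C@@H]2C1(OC)OC
F3 | step 7 | 2β-benzyloxy-9-methoxy-11,12,13-trinoreremophila-3,9(10)-dien-8-one | C1C[C@]2(C)C(C)=C[C@@H](OCc3ccccc3)CC2=C(OC)C1=O
F4 | step 9 | 2β-benzyloxy-9α-(methoxymethoxy)-10αH-11,12,13-trinoreremophil-3-en-8-one | C1C[C@]2(C)C(C)=C[C@@H](OCc3ccccc3)C[C@H]2[C@H](OCOC)C1=O
F5 | step 14 | 4-toluenesulfonylhydrazone of 20 | Cc1ccc(cc1)S(=O)(=O)NN=C1CC[C@]2(C)[C@@H](C)C[C@H](O[Si](C)(C)C(C)(C)C)C[C@H]2[C@@H]1OCOC
F6 | step 18 | 2α-(tert-butyldimethylsilyloxy)-7β-(trimethylsilylethynyl)-10αH-11,12,13-trinoreremophilane-8α,9α-diol | C[Si](C)(C)C#C[C@H]1C[C@]2(C)[C@@H](C)C[C@H](O[Si](C)(C)C(C)(C)C)C[C@H]2[C@H](O)[C@@H]1O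
F7 | step 18 | 2α-(tert-butyldimethylsilyloxy)-7β-ethynyl-10αH-11,12,13-trinoreremophilane-8α,9α-diol | C#C[C@H]1C[C@]2(C)[C@@H](C)C[C@H](O[Si](C)(C)C(C)(C)C)C[C@H]2[C@H](O)[C@@H]1O
F0 | step 19 | none | none
A1 | alternative 1 | ring-A dialdehyde (C8 and C9 aldehydes, 2-O-silyl) | O=C[C@@H](C(C)=C)C[C@]1(C)[C@@H](C)C[C@H](O[Si](C)(C)C(C)(C)C)C[C@H]1C=O
A2 | alternative 1 | 2-O-silyl 8α,9α-diol (identical with 26) | C=C(C)[C@H]1C[C@]2(C)[C@@H](C)C[C@H](O[Si](C)(C)C(C)(C)C)C[C@H]2[C@H](O)[C@@H]1O
A3 | alternative 2 | acyclic β-keto ester with E-trisubstituted alkene and vinyl ketone | COC(=O)CC(=O)C[C@H](C)/C(C)=C/[C@H](O[Si](C)(C)C(C)(C)C)C(=O)C=C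
A4 | alternative 2 | 1-carbomethoxy-9α-silyloxy trans-decalin-2,8-dione | C1C[C@]2(C)[C@@H](C)CC(=O)[C@H](C(=O)OC)[C@H]2[C@H](O[Si](C)(C)C(C)(C)C)C1=O
A5 | alternative 3 | α-methylene ketone aldehyde | O=CC[C@H](C)[C@@]1(C)CCCC(=O)C1=C
A6 | alternative 3 | 2α-hydroxy-4,5-dimethyl trans-decal-9-one | C1C[C@]2(C)[C@@H](C)C[C@H](O)C[C@H]2C(=O)C1
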